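All constants are made up; the flask was simulated.

Birch is the flask that changes temperature on the way; larch, alder and ash each stay at one temperature.

| setting | birch | larch | alder | ash |
|---|---|---|---|---|
| substrate | 0.050 M | 0.050 M | 0.050 M | 0.050 M |
| reagent | 1.50 equiv | 1.50 equiv | 1.50 equiv | 1.50 equiv |
| time | 3.0 d | 3.0 d | 3.0 d | 3.0 d |
| remark | at 55 °C until 2.0 d, from then on at −5 °C |  |  |  |
| temperature |  | 55 °C | −5 °C | 25 °C |

    2 substrate → homo dimer (k1 = 0.20 M⁻¹ h⁻¹, Ea1 = 61.0 kJ mol⁻¹)
    substrate + reagent → intermediate + released group (k2 = 0.75 M⁻¹ h⁻¹, Ea2 = 59.0 kJ mol⁻¹)
    intermediate → target (k3 = 0.033 h⁻¹, Ea3 = 100 kJ mol⁻¹)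
    target ⇌ isomer of the product (K4 = 0.55, k4 = 0.0076 h⁻¹, Ea4 = 94.0 kJ mol⁻¹, ΔH4 = 12.0 kJ mol⁻¹)
    (constants at 25 °C)

- percent here means substrate units held: one homo dimer counts as two
- where a step has two of a species, its rate is k times that concentration squared, and two are used at each turn
- all constants are for 25 °C and move with temperature by the activation energies and enthalpies

- the best flask by amount of target, in percent of the substrate charged; "all alike" if 1.5 percentage points covers them all (birch / larch / alder / ash / all alike)
- amount of target at the end, in percent of the substrate charged, birch
- amount of target at the end, in percent of the substrate charged, larch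
- amount of target at the end, in percent of the substrate charged, alder
- amount of target at the end, in percent of the substrate charged, ash

At 55 °C the isomerisation constant is 0.856, so 53.9% of the pair target plus isomer stands as target once that pair has relaxed: this fraction, one over one plus the constant, is the equilibrium share. Larch should reach it. Alder's relaxation half-life of 64.1 d, scaled by the factor 3600 raised to the ratio of the activation energies and corrected for the two constants, becomes 1.31 h in larch, far shorter than 3.0 d. The pair in larch should therefore stand under thermodynamic control.

The pair receives what the dimer spares. The constants for the reagent step and the dimer step stand in the ratio 3.75, and their activation energies differ by 2.00 kJ mol⁻¹, far less than either, so one ratio serves at each temperature. With two substrate used per dimer turn, the reagent step takes 73.8% of the substrate at the first moment, and the chain gives 39.8% target in larch.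

That first-moment share is the weak link, since [substrate] falls faster than [reagent] and the ratio between them climbs. Reckoned at half conversion, the share becomes 80.9%, and larch should hold 43.6%. Birch, which runs as larch until 2.0 d, should hold 43.6%, since at −5 °C the relaxation half-life of 64.1 d, as in alder, is long against 3.0 d. At 25 °C the equilibrium share is 64.5%, which gives ash 52.2%, though unfinished conversion pulls that figure down and target not yet relaxed pushes it up. Alder's intermediate step has a constant below 5.466 × 10⁻⁴ h⁻¹, so its target stays under 3.94%. The best flask by this reckoning is ash.

The forecast names ash, with 44.1% for birch, 43.9% for larch, 0.3% for alder and 49.3% for ash, a lower figure for ash than the reckoning above: “the kinetic overshoot of target still makes ash the best flask”.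

The simulation gives ash as the best flask, with 44.1% in birch, 43.9% in larch, 0.307% in alder and 50.3% in ash.

Birch holds 44.1% at the end because the isomerisation claims its part of the pair: without it, the same flask holds 81.5%. Larch's pair stands at a target share of 53.9%, against its equilibrium share of 53.9%. The pair in ash at 3.0 d has a target share of 81.5%, above its own 64.5%, which is kinetic control, and after 30.0 d that pair holds 82.5%, of which 64.5% is 53.2%, against a target of 53.2% in ash.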